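**Retrosynthetic overview**
1. Licoricidin ⇐ MOM/aryl‑TMS removal from a protected isoflavan; the pyran ring (ring C) is closed last by an intramolecular Mitsunobu O1–C2 etherification.
2. C4–C4a bond ⇐ Fe‑catalysed sp3–sp2 coupling of an (R)‑γ‑silyloxy alkyl bromide with a ring‑A aryl Grignard (from 5‑methoxyresorcinol; C‑8 blocked by TMS; prenyl put in by directed ortho‑metalation, DoM).
3. Key step: the bromide comes from a catalytic enantioselective desymmetrising ring‑opening (TMSBr, chiral squaramide) of an achiral, mirror‑symmetric 3‑aryloxetane; this one step sets C‑3.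
4. The 3‑aryloxetane ⇐ resorcinol: bis‑MOM ether, DoM/prenylation, then DoM/Fe‑Kumada coupling with 3‑iodooxetane.
5. Ring order: rings A and B are bought as arenes; the oxetane is a temporary symmetric ring that is opened; the chroman ring C is formed last.

Assumption: resorcinol, 5‑methoxyresorcinol, 3‑iodooxetane, prenyl bromide, MOMCl, SEMCl, TMSBr and TMSCl are catalogue chemicals. The chiral squaramide is treated as a catalyst and its preparation is not counted. Which catalyst antipode gives (R)‑9 on this ortho‑substituted aryl oxetane is assumed by analogy and must be confirmed on the first run.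

---

**Step 1**
Reactants: 1 resorcinol; 2 chloromethyl methyl ether
Product: 3 1,3‑bis(methoxymethoxy)benzene
Conditions: MOMCl, i‑Pr2NEt, CH2Cl2, 0 °C → rt
Reagents that add atoms: MOMCl, COCCl
Why: Double O‑alkylation (MOM acetal protection) installs the ortho‑directing groups needed for the next two metalations; MOM survives base, fluoride and Mitsunobu conditions.

**Step 2**
Reactants: 3; 4 prenyl bromide
Product: 5 1,3‑bis(methoxymethoxy)‑2‑(3‑methylbut‑2‑en‑1‑yl)benzene
Conditions: n‑BuLi, THF, 0 °C → rt; CuBr·SMe2, prenyl bromide, −78 °C → rt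
Reagents that add atoms: prenyl bromide, CC(C)=CCBr
Why: DoM occurs at the doubly activated C‑2 between the two OMOM groups, and Cu‑mediated SN2 allylation gives the linear prenyl arene.

**Step 3**
Reactants: 5; 6 3‑iodooxetane
Product: 7 3‑[2,4‑bis(methoxymethoxy)‑3‑(3‑methylbut‑2‑en‑1‑yl)phenyl]oxetane (achiral; mirror plane through oxetane O and C‑3)
Conditions: s‑BuLi, TMEDA, THF, −78 °C; MgBr2·OEt2, −78 → 0 °C; then 6, Fe(acac)3 (10 mol %), 0 °C → rt
Reagents that add atoms: 3‑iodooxetane, IC1COC1
Why: A second DoM ortho to OMOM (cold s‑BuLi/TMEDA to outrun lateral metalation of the prenyl CH2), Li→Mg exchange and an iron‑catalysed Kumada‑type sp2–sp3 coupling with the secondary iodide attach the oxetane.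

**Step 4 (key step)**
Reactants: 7; 8 bromotrimethylsilane
Product: 9 {[(2R)‑3‑bromo‑2‑[2,4‑bis(methoxymethoxy)‑3‑(3‑methylbut‑2‑en‑1‑yl)phenyl]propyl]oxy}trimethylsilane
Conditions: TMSBr (1.1 equiv), chiral tert‑leucine‑derived arylpyrrolidine squaramide (5 mol %, antipode giving R), TBME, −78 °C; Et3N quench, non‑aqueous work‑up (TMS ether kept)
Reagents that add atoms: TMSBr, C[Si](C)(C)Br
Why: Enantioselective desymmetrising oxetane ring‑opening under H‑bond‑donor anion‑binding catalysis: TMSBr silylates the oxetane oxygen and catalyst‑bound bromide opens one of the two enantiotopic CH2–O bonds, creating the future C‑3 as R; the low temperature is intended to spare the aryl MOM ethers and prenyl group.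

**Step 5**
Reactants: 10 5‑methoxyresorcinol; 11 2‑(trimethylsilyl)ethoxymethyl chloride
Product: 12 1‑methoxy‑3,5‑bis{[2‑(trimethylsilyl)ethoxy]methoxy}benzene
Conditions: SEMCl, i‑Pr2NEt, CH2Cl2, 0 °C → rt
Reagents that add atoms: SEMCl, C[Si](C)(C)CCOCCl
Why: SEM acetal protection gives ortho‑directing groups that are fluoride‑labile, so ring A can later be unmasked without touching the ring‑B MOM ethers.

**Step 6**
Reactants: 12; 13 chlorotrimethylsilane; 4 prenyl bromide
Product: 14 trimethyl{4‑methoxy‑3‑(3‑methylbut‑2‑en‑1‑yl)‑2,6‑bis{[2‑(trimethylsilyl)ethoxy]methoxy}phenyl}silane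
Conditions: n‑BuLi, THF, 0 °C; TMSCl, −78 °C → rt; then s‑BuLi/TMEDA, −78 → −40 °C; CuBr·SMe2, prenyl bromide, −78 °C → rt (one pot)
Reagents that add atoms: TMSCl, C[Si](C)(C)Cl; prenyl bromide, CC(C)=CCBr
Why: The first DoM goes to the most acidic site between the two OSEM groups and is capped with TMS as a traceless block (future C‑8–H), which forces the second DoM to one of the two equivalent positions between OMe and OSEM, where Cu‑mediated prenylation installs the ring‑A prenyl.

**Step 7**
Reactants: 14; 9
Product: 15 {(2R)‑2‑[2,4‑bis(methoxymethoxy)‑3‑prenylphenyl]‑3‑[2‑methoxy‑3‑prenyl‑4,6‑bis(SEM‑oxy)‑5‑(trimethylsilyl)phenyl]propoxy}trimethylsilane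
Conditions: 14 (1.3 equiv), s‑BuLi/TMEDA, THF, −78 °C; MgBr2·OEt2; slow addition to 9, FeCl3 (5 mol %), TMEDA, THF, 0 °C → rt
Reagents that add atoms: none (both fragments are the reactants)
Why: The only remaining ring hydrogen of 14 (between OMe and OSEM) is lithiated by DoM, transmetalated to Mg and joined to the primary bromide by iron‑catalysed Kumada‑type sp2–sp3 cross‑coupling; bond formation is at the CH2 next to the stereocentre, so C‑3 is untouched.

**Step 8**
Reactants: 15
Product: 16 4‑{(2R)‑2‑[2,4‑bis(methoxymethoxy)‑3‑prenylphenyl]‑3‑hydroxypropyl}‑5‑methoxy‑6‑prenyl‑2‑(trimethylsilyl)benzene‑1,3‑diol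
Conditions: TBAF (6 equiv), THF/DMPU, 60 °C, degassed
Reagents that add atoms: none
Why: Fluoride cleaves both aryl SEM ethers and the primary O–TMS while aryl MOM ethers are inert, exposing only the ring‑A phenols and the primary alcohol (any aryl–TMS lost here is harmless, since C‑8 ends as H).

**Step 9**
Reactants: 16
Product: 17 (3R)‑3‑[2,4‑bis(methoxymethoxy)‑3‑prenylphenyl]‑5‑methoxy‑6‑prenyl‑8‑(trimethylsilyl)chroman‑7‑ol
Conditions: PPh3, DIAD, THF (0.01 M), 0 °C → rt
Reagents that add atoms: none
Why: Intramolecular Mitsunobu etherification: only the phenol ortho to the side chain can reach the activated primary carbon (6‑exo‑tet), the ring‑B 2′‑oxygen is still MOM‑blocked so no dihydrobenzofuran can form, and SN2 at CH2 leaves C‑3 unchanged.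

**Step 10**
Reactants: 17
Product: 18 licoricidin, (3R)‑3‑(2,4‑dihydroxy‑3‑prenylphenyl)‑5‑methoxy‑6‑prenylchroman‑7‑ol
Conditions: 3 M HCl, MeOH/THF, rt → 40 °C, monitored closely
Reagents that add atoms: none
Why: Acid‑catalysed acetal hydrolysis removes both MOM groups and ipso‑protodesilylates the electron‑rich aryl–TMS at C‑8; the conditions are kept mild to avoid acid cyclisation of the prenyl groups onto the neighbouring phenols.

---

**Compound list**
1 | resorcinol | Oc1cccc(O)c1 | starting material
2 | chloromethyl methyl ether (MOMCl) | COCCl | starting material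
3 | 1,3‑bis(methoxymethoxy)benzene | COCOc1cccc(OCOC)c1 | intermediate
4 | prenyl bromide | CC(C)=CCBr | starting material
5 | 1,3‑bis(methoxymethoxy)‑2‑prenylbenzene | COCOc1cccc(OCOC)c1CC=C(C)C | intermediate
6 | 3‑iodooxetane | IC1COC1 | starting material
7 | 3‑[2,4‑bis(methoxymethoxy)‑3‑prenylphenyl]oxetane | COCOc1ccc(C2COC2)c(OCOC)c1CC=C(C)C | intermediate
8 | bromotrimethylsilane | C[Si](C)(C)Br | starting material
9 | (R)‑3‑bromo‑2‑aryl‑propyl TMS ether | BrC[C@H](c1ccc(OCOC)c(CC=C(C)C)c1OCOC)CO[Si](C)(C)C | intermediate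
10 | 5‑methoxyresorcinol | COc1cc(O)cc(O)c1 | starting material
11 | SEM chloride | C[Si](C)(C)CCOCCl | starting material
12 | 1‑methoxy‑3,5‑bis(SEM‑oxy)benzene | COc1cc(OCOCC[Si](C)(C)C)cc(OCOCC[Si](C)(C)C)c1 | intermediate
13 | chlorotrimethylsilane | C[Si](C)(C)Cl | starting material
14 | TMS‑blocked, prenylated ring‑A arene | COc1cc(OCOCC[Si](C)(C)C)c([Si](C)(C)C)c(OCOCC[Si](C)(C)C)c1CC=C(C)C | intermediate
15 | (R)‑coupled diaryl propyl TMS ether | COc1c(C[C@H](c2ccc(OCOC)c(CC=C(C)C)c2OCOC)CO[Si](C)(C)C)c(OCOCC[Si](C)(C)C)c([Si](C)(C)C)c(OCOCC[Si](C)(C)C)c1CC=C(C)C | intermediate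
16 | (R)‑resorcinol diol / primary alcohol | COc1c(C[C@H](c2ccc(OCOC)c(CC=C(C)C)c2OCOC)CO)c(O)c([Si](C)(C)C)c(O)c1CC=C(C)C | intermediate
17 | (3R)‑8‑TMS, 2′,4′‑di‑O‑MOM licoricidin | COc1c(CC=C(C)C)c(O)c([Si](C)(C)C)c2c1C[C@H](c1ccc(OCOC)c(CC=C(C)C)c1OCOC)CO2 | intermediate
18 | licoricidin | COc1c(CC=C(C)C)c(O)cc2c1C[C@H](c1ccc(O)c(CC=C(C)C)c1O)CO2 | target

---

**Totals**
Total steps: 10. Longest linear sequence: 8 (1 → 3 → 5 → 7 → 9 → 15 → 16 → 17 → 18); ring A joins after 2 steps.

**Three steps most likely to fail, with fallbacks**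
1. Step 4 (desymmetrisation). Risks: TMSBr or adventitious HBr attacking the aryl MOM ethers or prenyl group, the ortho‑OMOM oxygen opening the activated oxetane to a dihydrobenzofuran, and lower ee with an ortho‑substituted aryl. Fallback: switch to the prochiral 2‑aryl‑propane‑1,3‑diol (from the arylmalonate by reduction) and desymmetrise by catalytic enantioselective mono‑acylation (dinuclear‑zinc or lipase), then convert the free arm to the bromide; the ester arm replaces OTMS.
2. Step 7 (fragment coupling). Risks: lateral metalation of the prenyl CH2 in 14, a sluggish di‑ortho‑substituted aryl Grignard, and E2 of the β‑branched bromide. Fallback: couple 9 with the TMS‑blocked but not yet prenylated arene (no benzylic/allylic CH), close the chroman, and install the ring‑A prenyl last by ortho‑C‑prenylation (or 1,1‑dimethylallyl ether/Claisen) of the free 7‑OH, where C‑6 is the only open ortho site while C‑8 still carries TMS.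
3. Step 3 (oxetane installation). Risks: lateral metalation of 5 and a low‑yielding Fe coupling with 3‑iodooxetane. Fallback: reverse the order — start from 4‑bromoresorcinol bis‑MOM ether, form the Grignard by Br/Mg exchange and couple with 3‑iodooxetane, then prenylate by DoM at the position between the two OMOM groups.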